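**Plan**

- Core numbering used here: 2,8-dioxabicyclo[3.2.1]octane with ketal carbon C1, ring oxygen O2, alkenyl-bearing C3, C4H2, methyl-bearing C5, C6H2, C7H2 and bridging O8. O2 is the only atom between C1 and C3; without it the carbocycle C1–C7–C6–C5–C4–C3 bridged by O8 is a 7-oxabicyclo[2.2.1]heptane, so a C3 ketone next to bridgehead C1 can take up O2 by Baeyer–Villiger insertion.
- Cuts: ArCH2–CH(OAc) (benzylzinc to an α-hydroxy aldehyde); C3–alkenyl (alkenylzinc to the lactol); C1–O2 (Baeyer–Villiger); O8–C1 (transannular epoxide opening); two cyclohexene bonds (Diels–Alder of a 2-substituted butadiene with methacrolein); diene–carbinol bond (Grignard addition to 2,2-dimethyl-1,3-dioxan-5-one).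
- Forward order of rings: cyclohexene, then the O8 bridge (7-oxabicyclo[2.2.1]heptan-2-one), then O2 insertion, then lactol opening, alkenylation at C3 and re-ketalisation; the side chain and the hydroquinone come last.
- Stereochemistry: C5 (and through the bridge C1) from the catalyst-controlled Diels–Alder step; C3 from the amino-alcohol ligand in the alkenylzinc addition; the tertiary carbinol from lipase differentiation of two hydroxymethyl groups; the CH(OAc) centre from chelation-controlled benzylzinc addition.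

Key step: step 7

Assumption: the sense of induction of the two chiral controllers (oxazaborolidinium salt in step 3, amino alcohol in step 11) is taken from their standard models; if a model fails, the enantiomeric controller is used and nothing else changes.

**Step 1**
Reactants: 1 chloroprene (2-chlorobuta-1,3-diene); 2 2,2-dimethyl-1,3-dioxan-5-one
Product: 4 5-(buta-1,3-dien-2-yl)-2,2-dimethyl-1,3-dioxan-5-ol, via buta-1,3-dien-2-ylmagnesium chloride 3 (not isolated)
Conditions: Mg, ZnCl2 (cat.), BrCH2CH2Br (cat.), THF, reflux; then 2, THF, −78 → 0 °C; aq. NH4Cl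
Reagents that add atoms: none
Why: Grignard addition to a ketone, in which the alkenylmagnesium chloride from chloroprene should attack the inductively activated dioxanone carbonyl at low temperature faster than it enolises it; no stereocentre arises because the dioxane is symmetric.

**Step 2**
Reactants: 4 5-(buta-1,3-dien-2-yl)-2,2-dimethyl-1,3-dioxan-5-ol
Product: 5 [5-(buta-1,3-dien-2-yl)-2,2-dimethyl-1,3-dioxan-5-yl]oxy(triethyl)silane
Conditions: Et3SiOSO2CF3, 2,6-lutidine, CH2Cl2, −78 → 0 °C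
Reagents that add atoms: triethylsilyl trifluoromethanesulfonate, CC[Si](CC)(CC)OS(=O)(=O)C(F)(F)F
Why: Silylation of a hindered tertiary alcohol with a silyl triflate and a hindered pyridine base, which removes the only protic group before the Lewis-acid step and prevents later migration of the acetonide onto the tertiary oxygen.

**Step 3**
Reactants: 5 [5-(buta-1,3-dien-2-yl)-2,2-dimethyl-1,3-dioxan-5-yl]oxy(triethyl)silane; 6 methacrolein (2-methylprop-2-enal)
Product: 7 (1R)-4-[2,2-dimethyl-5-(triethylsilyloxy)-1,3-dioxan-5-yl]-1-methylcyclohex-3-ene-1-carbaldehyde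
Conditions: salt of (R)-1-(2-methylphenyl)-3,3-diphenyltetrahydro-1H,3H-pyrrolo[1,2-c][1,3,2]oxazaborole with (CF3SO2)2NH (20 mol %), 6 (5 equiv), CH2Cl2, −78 → −40 °C
Reagents that add atoms: none
Why: Enantioselective Diels–Alder reaction in which the cationic oxazaborolidine binds s-trans methacrolein through boron and a formyl C–H···O contact, the 2-substituted diene adds in the "para" sense usual under Lewis-acid catalysis, and shielding of one enal face (attack on the Si face of the α-carbon) should set the quaternary centre as R.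

**Step 4**
Reactants: 7 (1R)-4-[2,2-dimethyl-5-(triethylsilyloxy)-1,3-dioxan-5-yl]-1-methylcyclohex-3-ene-1-carbaldehyde
Product: 9 (1R,4R,6S)-1-[2,2-dimethyl-5-(triethylsilyloxy)-1,3-dioxan-5-yl]-4-methyl-7-oxabicyclo[4.1.0]heptan-4-yl formate, via epoxy aldehyde 8 (not isolated)
Conditions: 3-ClC6H4CO3H (3 equiv), NaHCO3, CH2Cl2, 0 → 23 °C
Reagents that add atoms: 3-chloroperoxybenzoic acid, OOC(=O)c1cccc(Cl)c1
Why: Prilezhaev epoxidation followed in the same flask by Baeyer–Villiger oxidation of the α-quaternary aldehyde (the tertiary alkyl group migrates with retention to give the formate); the peracid should approach the ring alkene mainly anti to the pseudoaxial formyl group, and the minor syn epoxide is carried along because both series converge at the ketone of step 6.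

**Step 5**
Reactants: 9 (1R,4R,6S)-1-[2,2-dimethyl-5-(triethylsilyloxy)-1,3-dioxan-5-yl]-4-methyl-7-oxabicyclo[4.1.0]heptan-4-yl formate
Product: 11 (1S,2S,4R)-1-[2,2-dimethyl-5-(triethylsilyloxy)-1,3-dioxan-5-yl]-4-methyl-7-oxabicyclo[2.2.1]heptan-2-ol, via epoxy alcohol 10 (not isolated)
Conditions: K2CO3 (0.2 equiv), CH3OH, 0 °C; filtration and solvent change; camphor-10-sulfonic acid (10 mol %), CH2Cl2, 0 → 23 °C
Reagents that add atoms: none
Why: Transesterification frees the tertiary alcohol, and acid-catalysed transannular epoxide opening should then close the oxygen bridge by backside attack of that hydroxyl, through a boat, on the fully substituted epoxide carbon (the only one it can reach, inversion there), leaving the secondary alcohol endo.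

**Step 6**
Reactants: 11 (1S,2S,4R)-1-[2,2-dimethyl-5-(triethylsilyloxy)-1,3-dioxan-5-yl]-4-methyl-7-oxabicyclo[2.2.1]heptan-2-ol
Product: 12 (1R,4R)-1-[2,2-dimethyl-5-(triethylsilyloxy)-1,3-dioxan-5-yl]-4-methyl-7-oxabicyclo[2.2.1]heptan-2-one
Conditions: Dess–Martin periodinane, NaHCO3, CH2Cl2, 0 → 23 °C
Reagents that add atoms: none
Why: Dess–Martin oxidation of a hindered secondary alcohol under buffered, non-basic conditions, which avoids β-elimination of the bridging oxygen from the β-alkoxy ketone and erases the carbinol centre, so that both epimers give one ketone.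

**Step 7**
Reactants: 12 (1R,4R)-1-[2,2-dimethyl-5-(triethylsilyloxy)-1,3-dioxan-5-yl]-4-methyl-7-oxabicyclo[2.2.1]heptan-2-one
Product: 13 (1S,5R)-1-[2,2-dimethyl-5-(triethylsilyloxy)-1,3-dioxan-5-yl]-5-methyl-2,8-dioxabicyclo[3.2.1]octan-3-one
Conditions: 3-ClC6H4CO3H (2.5 equiv), NaHCO3, CH2Cl2, 0 → 23 °C
Reagents that add atoms: 3-chloroperoxybenzoic acid, OOC(=O)c1cccc(Cl)c1
Why: The peracid adds to the C2 carbonyl of 12 to give the Criegee adduct, and bridgehead carbon C1 then shifts from carbon to oxygen with loss of 3-chlorobenzoate, keeping its configuration. The closest known reaction is the Baeyer–Villiger oxidation of 7-oxabicyclo[2.2.1]heptan-2-ones, which gives 2,8-dioxabicyclo[3.2.1]octan-3-ones by bridgehead migration. No ring closes by cyclisation: the inserted oxygen enlarges the cyclohexanone ring to the seven-membered lactone ring, and the six-membered 1,3-dioxane ring (C1, O2, C3, C4, C5, O8) appears in the same event. No stereocentre is created; C1 migrates with retention and C5 is untouched, the descriptor of C1 changing from R to S only through the new substituent priorities. The step needs regioselectivity (C1, not the C3 methylene, must migrate) and chemoselectivity: the first is secured by the ring oxygen on C1 and its full substitution, the second by the absence of any alkene or arene in 12 and by the bicarbonate buffer that spares the acetonide and silyl ether.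

**Step 8**
Reactants: 13 (1S,5R)-1-[2,2-dimethyl-5-(triethylsilyloxy)-1,3-dioxan-5-yl]-5-methyl-2,8-dioxabicyclo[3.2.1]octan-3-one
Product: 14 (1S,5R)-1-[2,2-dimethyl-5-(triethylsilyloxy)-1,3-dioxan-5-yl]-5-methyl-2,8-dioxabicyclo[3.2.1]octan-3-ol (both C3 anomers)
Conditions: Al(i-C4H9)2H (1.2 equiv), CH2Cl2, −78 °C; aq. potassium sodium tartrate
Reagents that add atoms: none
Why: Partial reduction of a lactone to the lactol with one hydride equivalent at −78 °C, where the aluminium hemiacetal survives until work-up; the anomeric centre is of no consequence.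

**Step 9**
Reactants: 15 5-bromo-2-methylpent-2-ene
Product: 16 6-methylhept-5-en-1-yne
Conditions: LiC≡CH·H2NCH2CH2NH2, DMSO, 10 → 23 °C
Reagents that add atoms: lithium acetylide–ethane-1,2-diamine complex, [Li]C#C.NCCN
Why: SN2 alkylation of lithium acetylide by a primary homoallylic bromide in a dipolar aprotic solvent.

**Step 10**
Reactants: 16 6-methylhept-5-en-1-yne
Product: 18 (1E)-1-iodo-2,6-dimethylhepta-1,5-diene, via alkenyldimethylalane 17 (not isolated)
Conditions: Al(CH3)3 (2 equiv), Zr(C5H5)2Cl2 (0.25 equiv), CH2Cl2, 23 °C; then I2, THF, −30 → 0 °C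
Reagents that add atoms: trimethylaluminium, C[Al](C)C; iodine, II
Why: Negishi zirconium-catalysed carboalumination (syn addition of methyl and aluminium across the terminal alkyne, aluminium at the terminus) followed by iododealumination with retention, which fixes the E trisubstituted alkene.

**Step 11**
Reactants: 14 (1S,5R)-1-[2,2-dimethyl-5-(triethylsilyloxy)-1,3-dioxan-5-yl]-5-methyl-2,8-dioxabicyclo[3.2.1]octan-3-ol; 18 (1E)-1-iodo-2,6-dimethylhepta-1,5-diene
Product: 21 (4R,6S,7E)-1-[2,2-dimethyl-5-(triethylsilyloxy)-1,3-dioxan-5-yl]-4,6-dihydroxy-4,8,12-trimethyltrideca-7,11-dien-1-one (handled as its mixture with the cyclic hemiketals), via alkenyllithium 19 (not isolated), via ethyl(alkenyl)zinc 20 (not isolated)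
Conditions: 18 (3.5 equiv), tert-butyllithium (7 equiv), Et2O, −78 °C; C2H5ZnCl (from Zn(C2H5)2 + ZnCl2), −78 → 0 °C; N,N,N′,N′-tetraethylethane-1,2-diamine; (2R)-3-exo-morpholinoisoborneol (10 mol %); then 14, toluene, 0 → 23 °C; aq. NH4Cl
Reagents that add atoms: none
Why: Proposed new method: the first equivalent of the organozinc converts the lactol into its zinc alkoxide, whose hydroxy-aldehyde tautomer (aldehyde at C3, zinc hemiketalate at C1) should enter the amino-alcohol–zinc cycle so that the alkenyl group of the mixed ethyl(alkenyl)zinc is delivered to the Re face of the aldehyde as in the Noyori model for this ligand series, setting the allylic carbinol as S, while the masked ketone and the base-sensitive β-alkoxy aldehyde are spared by the non-basic reagent; the closest known reactions are amino-alcohol-catalysed alkenylzinc additions to free aldehydes and Grignard additions to lactols through the same ring–chain tautomerism.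

**Step 12**
Reactants: 21 (4R,6S,7E)-1-[2,2-dimethyl-5-(triethylsilyloxy)-1,3-dioxan-5-yl]-4,6-dihydroxy-4,8,12-trimethyltrideca-7,11-dien-1-one
Product: 22 2-[(1R,3S,5R)-3-[(1E)-2,6-dimethylhepta-1,5-dien-1-yl]-5-methyl-2,8-dioxabicyclo[3.2.1]octan-1-yl]propane-1,2,3-triol
Conditions: HF (48 % aq.), CH3CN–THF, 0 → 23 °C
Reagents that add atoms: none
Why: Desilylation and acetonide hydrolysis with concomitant intramolecular ketalisation, in which only the tertiary and the allylic hydroxyl can bridge the ketone, so the 2,8-dioxabicyclo[3.2.1]octane should form under thermodynamic control with C1 fixed by C5 and C3, the C3–O bond unbroken and the alkenyl group equatorial (exo).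

**Step 13**
Reactants: 22 2-[(1R,3S,5R)-3-[(1E)-2,6-dimethylhepta-1,5-dien-1-yl]-5-methyl-2,8-dioxabicyclo[3.2.1]octan-1-yl]propane-1,2,3-triol
Product: 23 (2R)-2-[(1R,3S,5R)-3-[(1E)-2,6-dimethylhepta-1,5-dien-1-yl]-5-methyl-2,8-dioxabicyclo[3.2.1]octan-1-yl]-2,3-dihydroxypropyl acetate
Conditions: Burkholderia cepacia lipase (Amano PS, immobilised), vinyl acetate, tert-butyl methyl ether, 30 °C
Reagents that add atoms: vinyl acetate, CC(=O)OC=C
Why: Lipase-catalysed transesterification with an enol ester as irreversible acyl donor, a known way to differentiate the hydroxymethyl groups of 2-substituted glycerols, in which the enzyme should acylate one of the two diastereotopic arms and leave the tertiary hydroxyl alone, creating the carbinol stereocentre (2R at this stage).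

**Step 14**
Reactants: 23 (2R)-2-[(1R,3S,5R)-3-[(1E)-2,6-dimethylhepta-1,5-dien-1-yl]-5-methyl-2,8-dioxabicyclo[3.2.1]octan-1-yl]-2,3-dihydroxypropyl acetate
Product: 24 (2S)-2-[(1R,3S,5R)-3-[(1E)-2,6-dimethylhepta-1,5-dien-1-yl]-5-methyl-2,8-dioxabicyclo[3.2.1]octan-1-yl]-2-hydroxy-3-oxopropyl acetate
Conditions: Dess–Martin periodinane, NaHCO3, CH2Cl2, 0 °C; used at once
Reagents that add atoms: none
Why: Dess–Martin oxidation of the remaining primary alcohol, tolerated by the trisubstituted alkenes and the ketal; the α-carbon is fully substituted, so the α-hydroxy aldehyde can neither epimerise nor eliminate acetate.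

**Step 15**
Reactants: 25 1,4-dimethoxy-2-methylbenzene (2,5-dimethoxytoluene)
Product: 26 1-(chloromethyl)-2,5-dimethoxy-4-methylbenzene
Conditions: (CH2O)n, HCl (conc. aq.), AcOH, 50 °C
Reagents that add atoms: formaldehyde (as paraformaldehyde), C=O; hydrogen chloride, Cl
Why: Blanc chloromethylation, an electrophilic aromatic substitution that should occur at the position para to methyl and ortho to methoxy, the least hindered activated site.

**Step 16**
Reactants: 24 (2S)-2-[(1R,3S,5R)-3-[(1E)-2,6-dimethylhepta-1,5-dien-1-yl]-5-methyl-2,8-dioxabicyclo[3.2.1]octan-1-yl]-2-hydroxy-3-oxopropyl acetate; 26 1-(chloromethyl)-2,5-dimethoxy-4-methylbenzene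
Product: 28 (2S,3R)-4-(2,5-dimethoxy-4-methylphenyl)-2-[(1R,3S,5R)-3-[(1E)-2,6-dimethylhepta-1,5-dien-1-yl]-5-methyl-2,8-dioxabicyclo[3.2.1]octan-1-yl]-2,3-dihydroxybutyl acetate, via benzylic zinc chloride 27 (not isolated)
Conditions: 26 (3 equiv), Zn dust, LiCl, THF, 23 °C; then 24, THF, −20 → 0 °C; aq. NH4Cl
Reagents that add atoms: none
Why: Addition of a LiCl-solubilised benzylic zinc chloride to an aldehyde under Cram chelation control, in which zinc bridges the aldehyde oxygen and the α-alkoxide and the benzyl group should enter from the side of the acetoxymethyl group, away from the bicyclic ketal, to give the 3R carbinol; the acetate is inert to the organozinc.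

**Step 17**
Reactants: 28 (2S,3R)-4-(2,5-dimethoxy-4-methylphenyl)-2-[(1R,3S,5R)-3-[(1E)-2,6-dimethylhepta-1,5-dien-1-yl]-5-methyl-2,8-dioxabicyclo[3.2.1]octan-1-yl]-2,3-dihydroxybutyl acetate
Product: 29 (2S,3R)-4-(2,5-dimethoxy-4-methylphenyl)-2-[(1R,3S,5R)-3-[(1E)-2,6-dimethylhepta-1,5-dien-1-yl]-5-methyl-2,8-dioxabicyclo[3.2.1]octan-1-yl]-2-hydroxybutane-1,3-diyl diacetate
Conditions: Ac2O, pyridine, 4-(dimethylamino)pyridine (cat.), CH2Cl2, 0 °C
Reagents that add atoms: acetic anhydride, CC(=O)OC(C)=O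
Why: Nucleophile-catalysed acylation that should acetylate the secondary alcohol only, since the tertiary alcohol flanked by two fully substituted carbons does not react under these mild conditions.

**Step 18**
Reactants: 29 (2S,3R)-4-(2,5-dimethoxy-4-methylphenyl)-2-[(1R,3S,5R)-3-[(1E)-2,6-dimethylhepta-1,5-dien-1-yl]-5-methyl-2,8-dioxabicyclo[3.2.1]octan-1-yl]-2-hydroxybutane-1,3-diyl diacetate
Product: 30 (2S,3R)-2-[(1R,3S,5R)-3-[(1E)-2,6-dimethylhepta-1,5-dien-1-yl]-5-methyl-2,8-dioxabicyclo[3.2.1]octan-1-yl]-2-hydroxy-4-(4-methyl-3,6-dioxocyclohexa-1,4-dien-1-yl)butane-1,3-diyl diacetate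
Conditions: (NH4)2Ce(NO3)6 (2.5 equiv), CH3CN–H2O, 0 °C, short reaction time
Reagents that add atoms: water, O
Why: Oxidative demethylation of a 1,4-dimethoxyarene to the p-quinone (two one-electron oxidations with water adding at the methoxy-bearing carbons), a reaction routinely run in the presence of isolated trisubstituted alkenes and esters; the bicyclic ketal should survive the brief acidic contact.

**Step 19**
Reactants: 30 (2S,3R)-2-[(1R,3S,5R)-3-[(1E)-2,6-dimethylhepta-1,5-dien-1-yl]-5-methyl-2,8-dioxabicyclo[3.2.1]octan-1-yl]-2-hydroxy-4-(4-methyl-3,6-dioxocyclohexa-1,4-dien-1-yl)butane-1,3-diyl diacetate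
Product: 31 (2S,3R)-4-(2,5-dihydroxy-4-methylphenyl)-2-[(1R,3S,5R)-3-[(1E)-2,6-dimethylhepta-1,5-dien-1-yl]-5-methyl-2,8-dioxabicyclo[3.2.1]octan-1-yl]-2-hydroxybutane-1,3-diyl diacetate
Conditions: Na2S2O4, H2O–Et2O (degassed), 23 °C
Reagents that add atoms: none
Why: Two-electron reduction of the quinone to the hydroquinone by dithionite under neutral two-phase conditions that leave both acetates and the ketal untouched.

**Compound list**

1 | chloroprene (2-chlorobuta-1,3-diene) | C=CC(Cl)=C | starting material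
2 | 2,2-dimethyl-1,3-dioxan-5-one | CC1(C)OCC(=O)CO1 | starting material
3 | buta-1,3-dien-2-ylmagnesium chloride | C=CC(=C)[Mg]Cl | intermediate (not isolated)
4 | 5-(buta-1,3-dien-2-yl)-2,2-dimethyl-1,3-dioxan-5-ol | C=CC(=C)C1(O)COC(C)(C)OC1 | intermediate
5 | [5-(buta-1,3-dien-2-yl)-2,2-dimethyl-1,3-dioxan-5-yl]oxy(triethyl)silane | C=CC(=C)C1(O[Si](CC)(CC)CC)COC(C)(C)OC1 | intermediate
6 | methacrolein (2-methylprop-2-enal) | CC(=C)C=O | starting material
7 | (1R)-4-[2,2-dimethyl-5-(triethylsilyloxy)-1,3-dioxan-5-yl]-1-methylcyclohex-3-ene-1-carbaldehyde | O=C[C@@]1(C)CC=C(CC1)C2(O[Si](CC)(CC)CC)COC(C)(C)OC2 | intermediate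
8 | (1R,4R,6S)-1-[2,2-dimethyl-5-(triethylsilyloxy)-1,3-dioxan-5-yl]-4-methyl-7-oxabicyclo[4.1.0]heptane-4-carbaldehyde (epoxide oxygen trans to formyl) | O=C[C@@]1(C)C[C@@H]2O[C@@]2(CC1)C3(O[Si](CC)(CC)CC)COC(C)(C)OC3 | intermediate (not isolated)
9 | (1R,4R,6S)-1-[2,2-dimethyl-5-(triethylsilyloxy)-1,3-dioxan-5-yl]-4-methyl-7-oxabicyclo[4.1.0]heptan-4-yl formate (epoxide oxygen trans to formyloxy) | O=CO[C@@]1(C)C[C@@H]2O[C@@]2(CC1)C3(O[Si](CC)(CC)CC)COC(C)(C)OC3 | intermediate
10 | (1R,4R,6S)-1-[2,2-dimethyl-5-(triethylsilyloxy)-1,3-dioxan-5-yl]-4-methyl-7-oxabicyclo[4.1.0]heptan-4-ol | O[C@@]1(C)C[C@@H]2O[C@@]2(CC1)C3(O[Si](CC)(CC)CC)COC(C)(C)OC3 | intermediate (not isolated)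
11 | (1S,2S,4R)-1-[2,2-dimethyl-5-(triethylsilyloxy)-1,3-dioxan-5-yl]-4-methyl-7-oxabicyclo[2.2.1]heptan-2-ol (2-endo alcohol) | C[C@]12CC[C@@](O1)(C3(O[Si](CC)(CC)CC)COC(C)(C)OC3)[C@@H](O)C2 | intermediate
12 | (1R,4R)-1-[2,2-dimethyl-5-(triethylsilyloxy)-1,3-dioxan-5-yl]-4-methyl-7-oxabicyclo[2.2.1]heptan-2-one | C[C@]12CC[C@@](O1)(C3(O[Si](CC)(CC)CC)COC(C)(C)OC3)C(=O)C2 | intermediate (precursor of the key step)
13 | (1S,5R)-1-[2,2-dimethyl-5-(triethylsilyloxy)-1,3-dioxan-5-yl]-5-methyl-2,8-dioxabicyclo[3.2.1]octan-3-one | CC[Si](CC)(CC)OC1(COC(C)(C)OC1)[C@]23CC[C@](C)(CC(=O)O2)O3 | intermediate (product of the key step)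
14 | (1S,5R)-1-[2,2-dimethyl-5-(triethylsilyloxy)-1,3-dioxan-5-yl]-5-methyl-2,8-dioxabicyclo[3.2.1]octan-3-ol (both C3 anomers) | CC[Si](CC)(CC)OC1(COC(C)(C)OC1)[C@]23CC[C@](C)(CC(O)O2)O3 | intermediate
15 | 5-bromo-2-methylpent-2-ene | CC(C)=CCCBr | starting material
16 | 6-methylhept-5-en-1-yne | C#CCCC=C(C)C | intermediate
17 | [(1E)-2,6-dimethylhepta-1,5-dien-1-yl]dimethylalane | C[Al](C)/C=C(\C)CCC=C(C)C | intermediate (not isolated)
18 | (1E)-1-iodo-2,6-dimethylhepta-1,5-diene | I/C=C(\C)CCC=C(C)C | intermediate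
19 | [(1E)-2,6-dimethylhepta-1,5-dien-1-yl]lithium | [Li]/C=C(\C)CCC=C(C)C | intermediate (not isolated)
20 | [(1E)-2,6-dimethylhepta-1,5-dien-1-yl](ethyl)zinc | CC[Zn]/C=C(\C)CCC=C(C)C | intermediate (not isolated)
21 | (4R,6S,7E)-1-[2,2-dimethyl-5-(triethylsilyloxy)-1,3-dioxan-5-yl]-4,6-dihydroxy-4,8,12-trimethyltrideca-7,11-dien-1-one (open form; equilibrates with cyclic hemiketals) | CC[Si](CC)(CC)OC1(COC(C)(C)OC1)C(=O)CC[C@@](C)(O)C[C@H](O)/C=C(\C)CCC=C(C)C | intermediate
22 | 2-[(1R,3S,5R)-3-[(1E)-2,6-dimethylhepta-1,5-dien-1-yl]-5-methyl-2,8-dioxabicyclo[3.2.1]octan-1-yl]propane-1,2,3-triol | OCC(O)(CO)[C@]12CC[C@](C)(C[C@@H](/C=C(\C)CCC=C(C)C)O1)O2 | intermediate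
23 | (2R)-2-[(1R,3S,5R)-3-[(1E)-2,6-dimethylhepta-1,5-dien-1-yl]-5-methyl-2,8-dioxabicyclo[3.2.1]octan-1-yl]-2,3-dihydroxypropyl acetate | CC(=O)OC[C@](O)(CO)[C@]12CC[C@](C)(C[C@@H](/C=C(\C)CCC=C(C)C)O1)O2 | intermediate
24 | (2S)-2-[(1R,3S,5R)-3-[(1E)-2,6-dimethylhepta-1,5-dien-1-yl]-5-methyl-2,8-dioxabicyclo[3.2.1]octan-1-yl]-2-hydroxy-3-oxopropyl acetate | CC(=O)OC[C@](O)(C=O)[C@]12CC[C@](C)(C[C@@H](/C=C(\C)CCC=C(C)C)O1)O2 | intermediate
25 | 1,4-dimethoxy-2-methylbenzene (2,5-dimethoxytoluene) | COc1ccc(OC)c(C)c1 | starting material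
26 | 1-(chloromethyl)-2,5-dimethoxy-4-methylbenzene | ClCc1cc(OC)c(C)cc1OC | intermediate
27 | (2,5-dimethoxy-4-methylbenzyl)zinc chloride | Cl[Zn]Cc1cc(OC)c(C)cc1OC | intermediate (not isolated)
28 | (2S,3R)-4-(2,5-dimethoxy-4-methylphenyl)-2-[(1R,3S,5R)-3-[(1E)-2,6-dimethylhepta-1,5-dien-1-yl]-5-methyl-2,8-dioxabicyclo[3.2.1]octan-1-yl]-2,3-dihydroxybutyl acetate | CC(=O)OC[C@](O)([C@@H](Cc1cc(OC)c(C)cc1OC)O)[C@]12CC[C@](C)(C[C@@H](/C=C(\C)CCC=C(C)C)O1)O2 | intermediate
29 | (2S,3R)-4-(2,5-dimethoxy-4-methylphenyl)-2-[(1R,3S,5R)-3-[(1E)-2,6-dimethylhepta-1,5-dien-1-yl]-5-methyl-2,8-dioxabicyclo[3.2.1]octan-1-yl]-2-hydroxybutane-1,3-diyl diacetate | CC(=O)OC[C@](O)([C@@H](Cc1cc(OC)c(C)cc1OC)OC(C)=O)[C@]12CC[C@](C)(C[C@@H](/C=C(\C)CCC=C(C)C)O1)O2 | intermediate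
30 | (2S,3R)-2-[(1R,3S,5R)-3-[(1E)-2,6-dimethylhepta-1,5-dien-1-yl]-5-methyl-2,8-dioxabicyclo[3.2.1]octan-1-yl]-2-hydroxy-4-(4-methyl-3,6-dioxocyclohexa-1,4-dien-1-yl)butane-1,3-diyl diacetate | CC(=O)OC[C@](O)([C@@H](CC1=CC(=O)C(C)=CC1=O)OC(C)=O)[C@]12CC[C@](C)(C[C@@H](/C=C(\C)CCC=C(C)C)O1)O2 | intermediate
31 | (2S,3R)-4-(2,5-dihydroxy-4-methylphenyl)-2-[(1R,3S,5R)-3-[(1E)-2,6-dimethylhepta-1,5-dien-1-yl]-5-methyl-2,8-dioxabicyclo[3.2.1]octan-1-yl]-2-hydroxybutane-1,3-diyl diacetate | CC(=O)OC[C@](O)([C@@H](Cc1cc(O)c(C)cc1O)OC(C)=O)[C@]12CC[C@](C)(C[C@@H](/C=C(\C)CCC=C(C)C)O1)O2 | target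

**Step count**

Total: 19 steps. Longest linear sequence: 16 steps (1–8, 11–14, 16–19); steps 9–10 and 15 make the two side fragments.

**Steps most likely to fail**

1. Step 11 (proposed method). The zinc lactolate may open to the aldehyde too slowly, and the substrate-bound zinc alkoxide may promote an unselective background addition, so that facial control at the allylic carbinol is poor. The fallback (organolithium addition to a lactone, then catalyst-controlled ketone reduction) sets out from lactone 13 and leaves out step 8. Alkenyllithium 19 (from 18 and tert-butyllithium, Et2O, −78 °C, 1.1 equiv) is added to 13 in THF at −78 °C and the tetrahedral alkoxide is quenched cold with aq. NH4Cl. This should give the ring-opened hydroxy enone (4R,7E)-1-[2,2-dimethyl-5-(triethylsilyloxy)-1,3-dioxan-5-yl]-4-hydroxy-4,8,12-trimethyltrideca-7,11-diene-1,6-dione F1, whose saturated ketone is masked as the five-membered hemiketal. Corey–Bakshi–Shibata reduction with (R)-1-methyl-3,3-diphenyltetrahydro-1H,3H-pyrrolo[1,2-c][1,3,2]oxazaborole (20 mol %) and catecholborane in toluene at −78 °C, with the alkenyl group as the large substituent, should deliver hydride to the Re face of the enone carbonyl. The route is rejoined at 21.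

2. Step 5. The anti epoxy alcohol may not reach the boat needed for backside attack at the inductively deactivated tertiary carbon. Acid may instead trigger a 1,2-shift from the silyloxy-bearing carbon or participation of an acetonide oxygen, and low facial selectivity in step 4 would send material into the syn series. The fallback makes the syn epoxide on purpose and closes it by ionisation with retention, as in the terpinen-4-ol to 2-hydroxy-1,4-cineole series. It sets out from aldehyde 7: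
   - NaBH4 in CH3OH at 0 °C gives [(1R)-4-[2,2-dimethyl-5-(triethylsilyloxy)-1,3-dioxan-5-yl]-1-methylcyclohex-3-en-1-yl]methanol F2.
   - Hydroxyl-directed epoxidation with VO(C5H7O2)2 (cat.) and tert-butyl hydroperoxide in toluene gives the syn epoxy alcohol [(1S,4R,6R)-1-[2,2-dimethyl-5-(triethylsilyloxy)-1,3-dioxan-5-yl]-4-methyl-7-oxabicyclo[4.1.0]heptan-4-yl]methanol F3.
   - Dess–Martin periodinane gives (1S,4R,6R)-1-[2,2-dimethyl-5-(triethylsilyloxy)-1,3-dioxan-5-yl]-4-methyl-7-oxabicyclo[4.1.0]heptane-4-carbaldehyde F4.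
   - Buffered 3-chloroperoxybenzoic acid gives (1S,4R,6R)-1-[2,2-dimethyl-5-(triethylsilyloxy)-1,3-dioxan-5-yl]-4-methyl-7-oxabicyclo[4.1.0]heptan-4-yl formate F5.
   - K2CO3 (cat.) in CH3OH frees (1S,4R,6R)-1-[2,2-dimethyl-5-(triethylsilyloxy)-1,3-dioxan-5-yl]-4-methyl-7-oxabicyclo[4.1.0]heptan-4-ol F6, which is not isolated.
   - 4-Toluenesulfonic acid (cat.) in CH2Cl2 should convert F6 into the exo alcohol (1S,2R,4R)-1-[2,2-dimethyl-5-(triethylsilyloxy)-1,3-dioxan-5-yl]-4-methyl-7-oxabicyclo[2.2.1]heptan-2-ol F7.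
   - Dess–Martin oxidation of F7 returns the route to ketone 12.

3. Step 13. The enzyme may discriminate the two diastereotopic hydroxymethyl groups poorly or in the wrong sense, turnover may be slow with the bulky triol, and acyl migration between the primary hydroxyls may erode the result. The fallback replaces the enzyme by a small-molecule catalyst and the acetate by a benzoate that is exchanged at the end. It sets out from triol 22:
   - Benzoyl chloride, triethylamine and CuCl2 (5 mol %) with 2,2′-(propane-2,2-diyl)bis[(4R)-4-phenyl-4,5-dihydro-1,3-oxazole] (or its enantiomer if the pairing is mismatched) in THF should give (2R)-2-[(1R,3S,5R)-3-[(1E)-2,6-dimethylhepta-1,5-dien-1-yl]-5-methyl-2,8-dioxabicyclo[3.2.1]octan-1-yl]-2,3-dihydroxypropyl benzoate F8.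
   - Dess–Martin oxidation gives (2S)-2-[(1R,3S,5R)-3-[(1E)-2,6-dimethylhepta-1,5-dien-1-yl]-5-methyl-2,8-dioxabicyclo[3.2.1]octan-1-yl]-2-hydroxy-3-oxopropyl benzoate F9.
   - Chelation-controlled addition of benzylic zinc chloride 27 gives (2S,3R)-4-(2,5-dimethoxy-4-methylphenyl)-2-[(1R,3S,5R)-3-[(1E)-2,6-dimethylhepta-1,5-dien-1-yl]-5-methyl-2,8-dioxabicyclo[3.2.1]octan-1-yl]-2,3-dihydroxybutyl benzoate F10.
   - K2CO3 (cat.) in CH3OH removes the benzoate to give (2S,3R)-4-(2,5-dimethoxy-4-methylphenyl)-2-[(1R,3S,5R)-3-[(1E)-2,6-dimethylhepta-1,5-dien-1-yl]-5-methyl-2,8-dioxabicyclo[3.2.1]octan-1-yl]butane-1,2,3-triol F11.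
   - Acetic anhydride, pyridine and catalytic 4-(dimethylamino)pyridine at 0 °C acetylate the primary and the secondary hydroxyl only, returning the route to diacetate 29.

**Further compounds**

F1 | step 11 | (4R,7E)-1-[2,2-dimethyl-5-(triethylsilyloxy)-1,3-dioxan-5-yl]-4-hydroxy-4,8,12-trimethyltrideca-7,11-diene-1,6-dione | CC[Si](CC)(CC)OC1(COC(C)(C)OC1)C(=O)CC[C@@](C)(O)CC(=O)/C=C(\C)CCC=C(C)C
F2 | step 5 | [(1R)-4-[2,2-dimethyl-5-(triethylsilyloxy)-1,3-dioxan-5-yl]-1-methylcyclohex-3-en-1-yl]methanol | OC[C@@]1(C)CC=C(CC1)C2(O[Si](CC)(CC)CC)COC(C)(C)OC2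
F3 | step 5 | [(1S,4R,6R)-1-[2,2-dimethyl-5-(triethylsilyloxy)-1,3-dioxan-5-yl]-4-methyl-7-oxabicyclo[4.1.0]heptan-4-yl]methanol | OC[C@@]1(C)C[C@H]2O[C@]2(CC1)C3(O[Si](CC)(CC)CC)COC(C)(C)OC3
F4 | step 5 | (1S,4R,6R)-1-[2,2-dimethyl-5-(triethylsilyloxy)-1,3-dioxan-5-yl]-4-methyl-7-oxabicyclo[4.1.0]heptane-4-carbaldehyde | O=C[C@@]1(C)C[C@H]2O[C@]2(CC1)C3(O[Si](CC)(CC)CC)COC(C)(C)OC3
F5 | step 5 | (1S,4R,6R)-1-[2,2-dimethyl-5-(triethylsilyloxy)-1,3-dioxan-5-yl]-4-methyl-7-oxabicyclo[4.1.0]heptan-4-yl formate | O=CO[C@@]1(C)C[C@H]2O[C@]2(CC1)C3(O[Si](CC)(CC)CC)COC(C)(C)OC3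
F6 | step 5 | (1S,4R,6R)-1-[2,2-dimethyl-5-(triethylsilyloxy)-1,3-dioxan-5-yl]-4-methyl-7-oxabicyclo[4.1.0]heptan-4-ol | O[C@@]1(C)C[C@H]2O[C@]2(CC1)C3(O[Si](CC)(CC)CC)COC(C)(C)OC3
F7 | step 5 | (1S,2R,4R)-1-[2,2-dimethyl-5-(triethylsilyloxy)-1,3-dioxan-5-yl]-4-methyl-7-oxabicyclo[2.2.1]heptan-2-ol | C[C@]12CC[C@@](O1)(C3(O[Si](CC)(CC)CC)COC(C)(C)OC3)[C@H](O)C2
F8 | step 13 | (2R)-2-[(1R,3S,5R)-3-[(1E)-2,6-dimethylhepta-1,5-dien-1-yl]-5-methyl-2,8-dioxabicyclo[3.2.1]octan-1-yl]-2,3-dihydroxypropyl benzoate | O=C(OC[C@](O)(CO)[C@]12CC[C@](C)(C[C@@H](/C=C(\C)CCC=C(C)C)O1)O2)c3ccccc3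
F9 | step 13 | (2S)-2-[(1R,3S,5R)-3-[(1E)-2,6-dimethylhepta-1,5-dien-1-yl]-5-methyl-2,8-dioxabicyclo[3.2.1]octan-1-yl]-2-hydroxy-3-oxopropyl benzoate | O=C(OC[C@](O)(C=O)[C@]12CC[C@](C)(C[C@@H](/C=C(\C)CCC=C(C)C)O1)O2)c3ccccc3
F10 | step 13 | (2S,3R)-4-(2,5-dimethoxy-4-methylphenyl)-2-[(1R,3S,5R)-3-[(1E)-2,6-dimethylhepta-1,5-dien-1-yl]-5-methyl-2,8-dioxabicyclo[3.2.1]octan-1-yl]-2,3-dihydroxybutyl benzoate | O=C(OC[C@](O)([C@@H](Cc3cc(OC)c(C)cc3OC)O)[C@]12CC[C@](C)(C[C@@H](/C=C(\C)CCC=C(C)C)O1)O2)c4ccccc4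
F11 | step 13 | (2S,3R)-4-(2,5-dimethoxy-4-methylphenyl)-2-[(1R,3S,5R)-3-[(1E)-2,6-dimethylhepta-1,5-dien-1-yl]-5-methyl-2,8-dioxabicyclo[3.2.1]octan-1-yl]butane-1,2,3-triol | OC[C@](O)([C@@H](Cc3cc(OC)c(C)cc3OC)O)[C@]12CC[C@](C)(C[C@@H](/C=C(\C)CCC=C(C)C)O1)O2
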